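How far does the partner pull substrate down in the east flask by 42 h, and how does the starting rate answer to each charge?

| flask | substrate | partner | time |
|---|---|---|---|
| north-west | 0.300 M | 0.450 M |  |
| south | 0.900 M | 0.450 M |  |
| south-west | 0.300 M | 0.230 M |  |
| east | 0.300 M | 0.0980 M | 42 h |

| north-west run: time / h | north-west run: [substrate] / M | south run: time / h | south run: [substrate] / M | south-west run: time / h | south-west run: [substrate] / M |
|---|---|---|---|---|---|
| 5.2 | 0.0263 | 5.2 | 0.4646 | 5.2 | 0.1025 |
| 10 | 0.0228 | 10 | 0.4641 | 10 | 0.1008 |
| 16 | 0.0192 | 16 | 0.4596 | 16 | 0.0964 |
| 21 | 0.0178 | 21 | 0.4582 | 21 | 0.0942 |
| 26 | 0.0134 | 26 | 0.4535 | 26 | 0.0921 |
| 32 | 0.0104 | 32 | 0.4524 | 32 | 0.0874 |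
| 37 | 0.0065 | 37 | 0.4514 | 37 | 0.0850 |
| 42 | 0.0063 | 42 | 0.4503 | 42 | 0.0797 |

(standard deviation of a reading: 9 × 10⁻⁴ M)

- apparent order in [partner] of the starting rate, round the charge of the north-west run (the rate where two percent of its substrate have turned into target)
- apparent order in [substrate] of the starting rate, round the charge of the north-west run (the rate where two percent of its substrate have turned into target) (one fixed amount of target, the same in the runs compared)
- substrate in the east run at 42 h, as a share of the substrate charged
- which of these the readings show (the product binds the second partner / the product decays / nothing beyond the main steps / the product speeds the reaction / the second partner is lost by itself)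

- Overall: substrate + partner -> target.
- Constant volume, constant temperature.
- "The second partner" is partner.
- An order is taken over about fifteen percent of the charge, up and down.

The fastest rung is over before the first reading at 5.2 h. By then the north-west run has lost 91.2% of its substrate. I count that whole loss as held one to one with partner, 0.274 M in all, although part of it may already be target, and this count leaves 0.176 M of partner free. Held over free substrate times free partner is my holding constant, read from this one reading as 59.0 L mol⁻¹.

The slower rung is the fall of free substrate times free partner. In the south-west readings it falls at 0.0249 h⁻¹ early and 0.0605 h⁻¹ late, faster late than early. I read the held form as a resting state in balance with free substrate and free partner, and I read the quickening as target speeding its own formation.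

If the rate follows the held amount, the orders are the slopes of that amount. Differentiating the holding balance at the first north-west reading gives 0.197 in partner and 0.880 in substrate.

The east flask has less partner than substrate, so partner is the limiting reagent. With all partner taken, substrate stands at 67.3% of its charge. Putting that back through the holding constant frees some partner and gives 69.9%, and one more round gives 69.8%. Passage to target moves substrate from this value towards the floor, so I take the midpoint, 68.6%, at 42 h.

The forecast gives orders 1 in partner and 1 in substrate, 68% for the east run, and "the product decays", on the ground that “Target is therefore being drained slowly”.

The east run gives 68.4%, the orders are 0.21 in partner and 0.89 in substrate, and the readings show that the product speeds the reaction.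

    substrate + partner ⇌ intermediate, settled at all times (54.90 L mol⁻¹)
    substrate + partner → target (0.9684 L mol⁻¹ h⁻¹)
    substrate + partner + target → 2 target (11.95 L² mol⁻² h⁻¹)

The east value lies above the floor and below the twice-iterated value. The south-west run makes target at 0.71 of the north-west rate at equal target, and the holding constant on the south-west charge gives a held amount 0.721 of the north-west one.

The data were generated by integration for substances that don't exist, noise included.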